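**Strategy.** The whole carbon skeleton is cut back to one farnesyl chain. The key step exploits the spirovetivane pattern of the target: spiro carbon C5 joining cyclopentane C1–C5 (isopropenyl at C3) to cyclohexene C5–C10 (methyls at C6 and C10), which is the fold of farnesyl diphosphate. A sesquiterpene cyclase forms C3–C4, C5–C6 and, by a ring-contracting 1,2-shift, C5–C1, closing both rings and setting C3, C5 and C10 in one operation. Because farnesyl C8 is the migrating carbon and becomes C1, the precursor is (2E,6E,8R)-8-hydroxyfarnesyl diphosphate, which brings in the C1 oxygen with its configuration; the C8 ketone and C9 acetate then follow by enone chemistry.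

Key step: step 9

Remark: ring positions follow the spiro[4.5]decane name of the target (C1 ester carbon, C3 isopropenyl carbon, C5 spiro carbon, C8 ketone, C9 acetate carbon); acyclic compounds use farnesyl numbering, and diphosphates are drawn as free acids but handled as ammonium salts.

**Step 1**
Reactants: 1 geraniol
Product: 2 geranyl tert-butyldimethylsilyl ether
Conditions: TBSCl, imidazole, DMF, 0 °C to rt
Reagents that add atoms: tert-butyldimethylsilyl chloride, CC(C)(C)[Si](C)(C)Cl
Why: Imidazole-promoted silylation of a primary allylic alcohol (silyl ether formation) is routine and no stereocentre is involved.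

**Step 2**
Reactants: 2 geranyl tert-butyldimethylsilyl ether
Product: 4 (2E,6E)-8-(tert-butyldimethylsilyloxy)-2,6-dimethylocta-2,6-dienal, via allylic alcohol 3 (not isolated)
Conditions: SeO2 (cat.), t-BuOOH, salicylic acid (cat.), CH2Cl2, rt; then MnO2, CH2Cl2, rt
Reagents that add atoms: tert-butyl hydroperoxide, CC(C)(C)OO (terminal oxygen source; the oxygen is passed on by catalytic SeO2, O=[Se]=O)
Why: Riley allylic oxidation under catalytic SeO2/t-BuOOH conditions (ene reaction then [2,3]-sigmatropic shift) selects the E methyl group of the more electron-rich distal trisubstituted alkene and keeps the E geometry, and MnO2 oxidation of the allylic alcohol completes the conversion to the enal.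

**Step 3**
Reactants: 4 (2E,6E)-8-(tert-butyldimethylsilyloxy)-2,6-dimethylocta-2,6-dienal; 5 (+)-B-allyldiisopinocampheylborane
Product: 6 (4R,5E,9E)-11-(tert-butyldimethylsilyloxy)-5,9-dimethylundeca-1,5,9-trien-4-ol
Conditions: Et2O, −78 °C; then NaOH, H2O2, rt
Reagents that add atoms: none
Why: Brown allylboration through a closed chair transition state adds the allyl group 1,2 to the enal under reagent control, and the borane derived from (−)-α-pinene attacks the aldehyde face that gives the R carbinol (the sense that gives the R alcohol from benzaldehyde), which is C8 of the farnesyl chain.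

**Step 4**
Reactants: 6 (4R,5E,9E)-11-(tert-butyldimethylsilyloxy)-5,9-dimethylundeca-1,5,9-trien-4-ol
Product: 7 (4R,5E,9E)-11-(tert-butyldimethylsilyloxy)-5,9-dimethylundeca-1,5,9-trien-4-yl acetate
Conditions: Ac2O, Et3N, DMAP (cat.), CH2Cl2, 0 °C to rt
Reagents that add atoms: acetic anhydride, CC(=O)OC(C)=O
Why: DMAP-catalysed acetylation masks the secondary allylic alcohol as a base-labile ester that will survive chlorination and diphosphorylation and can later be removed without acid, with no change at the carbinol centre.

**Step 5**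
Reactants: 7 (4R,5E,9E)-11-(tert-butyldimethylsilyloxy)-5,9-dimethylundeca-1,5,9-trien-4-yl acetate; 8 2-methylbut-2-ene
Product: 9 (2E,6E,8R)-1-(tert-butyldimethylsilyloxy)-3,7,11-trimethyldodeca-2,6,10-trien-8-yl acetate
Conditions: second-generation Grubbs catalyst (H2IMes)(PCy3)Cl2Ru=CHPh (cat.), excess 8, CH2Cl2, 40 °C
Reagents that add atoms: none
Why: Olefin cross-metathesis between the monosubstituted terminal alkene and excess 2-methylbut-2-ene installs the trisubstituted prenyl terminus, the two internal trisubstituted alkenes being too hindered to engage the ruthenium carbene, and no alkene geometry arises.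

**Step 6**
Reactants: 9 (2E,6E,8R)-1-(tert-butyldimethylsilyloxy)-3,7,11-trimethyldodeca-2,6,10-trien-8-yl acetate
Product: 10 (2E,6E,8R)-8-acetoxyfarnesol
Conditions: HF·pyridine, pyridine, THF, 0 °C to rt
Reagents that add atoms: none
Why: Fluoride-driven cleavage of the primary silyl ether (desilylation) under pyridine-buffered conditions leaves the allylic acetate and the alkenes untouched.

**Step 7**
Reactants: 10 (2E,6E,8R)-8-acetoxyfarnesol
Product: 12 (2E,6E,8R)-8-acetoxyfarnesyl diphosphate, via allylic chloride 11 (not isolated)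
Conditions: N-chlorosuccinimide, Me2S, CH2Cl2, −30 to 0 °C; then (n-Bu4N)3HP2O7, MeCN, rt; Dowex 50WX8 (NH4+ form), aq. NH4HCO3, lyophilisation
Reagents that add atoms: tris(tetra-n-butylammonium) hydrogen diphosphate, CCCC[N+](CCCC)(CCCC)CCCC.CCCC[N+](CCCC)(CCCC)CCCC.CCCC[N+](CCCC)(CCCC)CCCC.OP(=O)([O-])OP(=O)([O-])[O-]
Why: Corey–Kim chlorination turns the primary allylic alcohol into the chloride 11 without allylic transposition, and SN2 displacement by the diphosphate anion at this unhindered primary carbon gives the diphosphate with the 2E geometry intact, the C8 acetate being inert to both reagents.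

**Step 8**
Reactants: 12 (2E,6E,8R)-8-acetoxyfarnesyl diphosphate
Product: 13 (2E,6E,8R)-8-hydroxyfarnesyl diphosphate
Conditions: K2CO3, MeOH/H2O, rt; then Dowex 50WX8 (NH4+ form), lyophilisation
Reagents that add atoms: none
Why: Mild carbonate hydrolysis (ester saponification by acyl–oxygen cleavage) frees the C8 hydroxyl with retention, and allylic diphosphates are stable to base, being labile only to acid.

**Step 9**
Reactants: 13 (2E,6E,8R)-8-hydroxyfarnesyl diphosphate
Product: 15 (1R,3S,5R,10R)-6,10-dimethyl-3-(prop-1-en-2-yl)spiro[4.5]dec-6-en-1-ol, via hydroxygermacrene 14 (not isolated)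
Conditions: recombinant premnaspirodiene synthase (Hyoscyamus muticus, His-tagged, from E. coli), MgCl2, HEPES buffer pH 7.5, DTT, 30 °C, pentane/Et2O overlay
Reagents that add atoms: none
Why: Mg2+-assisted loss of diphosphate from 13 gives the farnesyl cation, C10 of the distal alkene attacks C1 and a methyl proton is lost to give bound 14, reprotonation at C6 drives transannular attack of C2=C3 on C7 to a eudesmyl cation, a 1,2-hydride shift from C2 to C3 moves the charge to the ring-fusion carbon, and a Wagner–Meerwein shift of the carbinol carbon C8 from C7 to C2 followed by loss of a C6 proton gives 15 (farnesyl numbering). The closest known reaction type is the native class one sesquiterpene cyclase cascade of this synthase on farnesyl diphosphate, taken together with the known turnover of hydroxylated and ether-containing farnesyl diphosphate analogues by cyclases of the same class. The cyclohexene ring of 15 (C5–C10) closes in the transannular cation–olefin step (C5–C6, endo at the C2=C3 alkene of a cyclodeca-1,5-diene, chair-like), and the cyclopentane (C1–C5) arises from the macrocyclisation bond C3–C4 (exo at the distal alkene) and the ring-contracting 1,2-shift that forms C5–C1. C3 is fixed by the alkene face that the fold presents to the allyl cation, C10 by the suprafacial hydride shift, C5 by the stereospecific shift of C8 anti to that hydride, and C1 is carried over unchanged from C8 of 13 because a migrating carbon keeps its configuration. The step needs migration of the ring carbon and not of the angular methyl, which the active-site contour of this synthase secures, and it needs the hydroxyl to stay out of the cation chemistry, which is favoured by its trans placement to the C10 side chain in 14 and by the water-excluding pocket.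

**Step 10**
Reactants: 15 (1R,3S,5R,10R)-6,10-dimethyl-3-(prop-1-en-2-yl)spiro[4.5]dec-6-en-1-ol; 16 isobutyric anhydride
Product: 17 (1R,3S,5R,10R)-6,10-dimethyl-3-(prop-1-en-2-yl)spiro[4.5]dec-6-en-1-yl 2-methylpropanoate
Conditions: DMAP, Et3N, CH2Cl2, rt to 40 °C
Reagents that add atoms: none
Why: DMAP-catalysed acyl transfer from the anhydride esterifies the hindered secondary alcohol at oxygen, so C1 keeps its configuration.

**Step 11**
Reactants: 17 (1R,3S,5R,10R)-6,10-dimethyl-3-(prop-1-en-2-yl)spiro[4.5]dec-6-en-1-yl 2-methylpropanoate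
Product: 18 (1R,3S,5R,10R)-6,10-dimethyl-8-oxo-3-(prop-1-en-2-yl)spiro[4.5]dec-6-en-1-yl 2-methylpropanoate
Conditions: CrO3, 3,5-dimethylpyrazole, CH2Cl2, −20 °C
Reagents that add atoms: chromium trioxide, O=[Cr](=O)=O
Why: Allylic C–H oxidation with the CrO3–3,5-dimethylpyrazole complex converts the only ring methylene that is allylic to the trisubstituted alkene (C8, since C5 is quaternary) into the conjugated ketone, while the 1,1-disubstituted isopropenyl group and the ester are much less reactive.

**Step 12**
Reactants: 18 (1R,3S,5R,10R)-6,10-dimethyl-8-oxo-3-(prop-1-en-2-yl)spiro[4.5]dec-6-en-1-yl 2-methylpropanoate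
Product: 19 (1R,3S,5R,9R,10S)-9-acetoxy-6,10-dimethyl-8-oxo-3-(prop-1-en-2-yl)spiro[4.5]dec-6-en-1-yl 2-methylpropanoate (target)
Conditions: Mn(OAc)3·2H2O, benzene, reflux (Dean–Stark)
Reagents that add atoms: Mn(OAc)3 dihydrate, CC(=O)[O-].CC(=O)[O-].CC(=O)[O-].[Mn+3].O.O
Why: Alpha-prime acetoxylation of an enone with Mn(OAc)3 proceeds through the manganese enolate formed at C9, the only enolisable position next to the carbonyl apart from the vinylogous methyl, and acetate is delivered anti to the neighbouring C10 methyl to give the trans (9R) acetate, which is also the isomer favoured on equilibration.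

**Compound list**

1 | geraniol, (2E)-3,7-dimethylocta-2,6-dien-1-ol | CC(C)=CCC/C(C)=C/CO | starting material
2 | geranyl tert-butyldimethylsilyl ether | CC(C)=CCC/C(C)=C/CO[Si](C)(C)C(C)(C)C | intermediate
3 | (2E,6E)-8-(tert-butyldimethylsilyloxy)-2,6-dimethylocta-2,6-dien-1-ol | OC/C(C)=C/CC/C(C)=C/CO[Si](C)(C)C(C)(C)C | intermediate (not isolated)
4 | (2E,6E)-8-(tert-butyldimethylsilyloxy)-2,6-dimethylocta-2,6-dienal | O=C/C(C)=C/CC/C(C)=C/CO[Si](C)(C)C(C)(C)C | intermediate
5 | (+)-B-allyldiisopinocampheylborane, from (−)-α-pinene | C=CCB([C@H]1C[C@H]2C[C@@H]([C@@H]1C)C2(C)C)[C@H]1C[C@H]2C[C@@H]([C@@H]1C)C2(C)C | starting material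
6 | (4R,5E,9E)-11-(tert-butyldimethylsilyloxy)-5,9-dimethylundeca-1,5,9-trien-4-ol | C=CC[C@@H](O)/C(C)=C/CC/C(C)=C/CO[Si](C)(C)C(C)(C)C | intermediate
7 | (4R,5E,9E)-11-(tert-butyldimethylsilyloxy)-5,9-dimethylundeca-1,5,9-trien-4-yl acetate | C=CC[C@@H](OC(C)=O)/C(C)=C/CC/C(C)=C/CO[Si](C)(C)C(C)(C)C | intermediate
8 | 2-methylbut-2-ene | CC=C(C)C | starting material
9 | (2E,6E,8R)-1-(tert-butyldimethylsilyloxy)-3,7,11-trimethyldodeca-2,6,10-trien-8-yl acetate | CC(C)=CC[C@@H](OC(C)=O)/C(C)=C/CC/C(C)=C/CO[Si](C)(C)C(C)(C)C | intermediate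
10 | (2E,6E,8R)-8-acetoxyfarnesol, (2E,6E,8R)-1-hydroxy-3,7,11-trimethyldodeca-2,6,10-trien-8-yl acetate | CC(C)=CC[C@@H](OC(C)=O)/C(C)=C/CC/C(C)=C/CO | intermediate
11 | (2E,6E,8R)-1-chloro-3,7,11-trimethyldodeca-2,6,10-trien-8-yl acetate | CC(C)=CC[C@@H](OC(C)=O)/C(C)=C/CC/C(C)=C/CCl | intermediate (not isolated)
12 | (2E,6E,8R)-8-acetoxyfarnesyl diphosphate | CC(C)=CC[C@@H](OC(C)=O)/C(C)=C/CC/C(C)=C/COP(=O)(O)OP(=O)(O)O | intermediate
13 | (2E,6E,8R)-8-hydroxyfarnesyl diphosphate | CC(C)=CC[C@@H](O)/C(C)=C/CC/C(C)=C/COP(=O)(O)OP(=O)(O)O | intermediate (key-step precursor)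
14 | (8R,10S)-8-hydroxygermacrene A, farnesyl numbering, both ring alkenes E, enzyme-bound | C=C(C)[C@@H]1C[C@@H](O)/C(C)=C/CC/C(C)=C/C1 | intermediate (not isolated)
15 | (1R,3S,5R,10R)-6,10-dimethyl-3-(prop-1-en-2-yl)spiro[4.5]dec-6-en-1-ol | C=C(C)[C@@H]1C[C@@H](O)[C@@]2(C1)C(C)=CCC[C@H]2C | intermediate (key-step product)
16 | isobutyric anhydride | CC(C)C(=O)OC(=O)C(C)C | starting material
17 | (1R,3S,5R,10R)-6,10-dimethyl-3-(prop-1-en-2-yl)spiro[4.5]dec-6-en-1-yl 2-methylpropanoate | C=C(C)[C@@H]1C[C@@H](OC(=O)C(C)C)[C@@]2(C1)C(C)=CCC[C@H]2C | intermediate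
18 | (1R,3S,5R,10R)-6,10-dimethyl-8-oxo-3-(prop-1-en-2-yl)spiro[4.5]dec-6-en-1-yl 2-methylpropanoate | C=C(C)[C@@H]1C[C@@H](OC(=O)C(C)C)[C@@]2(C1)C(C)=CC(=O)C[C@H]2C | intermediate
19 | (1R,3S,5R,9R,10S)-9-acetoxy-6,10-dimethyl-8-oxo-3-(prop-1-en-2-yl)spiro[4.5]dec-6-en-1-yl 2-methylpropanoate | C=C(C)[C@@H]1C[C@@H](OC(=O)C(C)C)[C@@]2(C1)C(C)=CC(=O)[C@H](OC(C)=O)[C@H]2C | target

**Totals.** Total step count: 12. Longest linear sequence: 12 steps (1 to 19).

**Steps most likely to fail**

Step 9. The cascade may lose fidelity on the hydroxylated chain. The hydroxyl may capture a cationic centre as a cyclic ether, it may slow the acid-triggered transannular closure so that 14 is released, or it may tip the last shift towards methyl migration. The cyclase may also bind the analogue poorly. The fallback sets out from 12 and keeps the oxygen masked through the cyclization, so that it cannot act as a nucleophile or hydrogen-bond donor in the pocket. The acetoxy diphosphate 12 itself is incubated with the same synthase and should give (1R,3S,5R,10R)-6,10-dimethyl-3-(prop-1-en-2-yl)spiro[4.5]dec-6-en-1-yl acetate F1. Cleavage of the acetate with catalytic K2CO3 in MeOH then returns to the route at 15.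

Step 11. Site selectivity may be poor, with attack at the C6 methyl or at the isopropenyl group, or the product may be over-oxidised. The fallback sets out from 15 and moves the oxidation to the alcohol stage under enzyme control. The cytochrome P450 premnaspirodiene oxygenase of the same plant (CYP71D55), expressed in yeast together with its reductase, oxidises this ring methylene of the parent diene. It should take 15 through the allylic alcohol (1R,3S,5R,10R)-6,10-dimethyl-3-(prop-1-en-2-yl)spiro[4.5]dec-6-ene-1,8-diol F2 (C8 configuration as the enzyme sets it, erased in the next oxidation) to the hydroxy enone (1R,3S,5R,10R)-1-hydroxy-6,10-dimethyl-3-(prop-1-en-2-yl)spiro[4.5]dec-6-en-8-one F3. Esterification of F3 with 16 (DMAP, Et3N, CH2Cl2) rejoins the route at 18.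

Step 12. Regio- or facial selectivity may be poor (oxidation at the vinylogous C6 methyl, or formation of the cis acetate), and radical side reactions at the alkenes may occur. The fallback sets out from 18 and goes through the lithium enolate. LiHMDS (THF, −78 °C) removes the C9 proton kinetically, and 2-(phenylsulfonyl)-3-phenyloxaziridine hydroxylates the enolate anti to the C10 methyl without touching the alkenes. This should give (1R,3S,5R,9R,10S)-9-hydroxy-6,10-dimethyl-8-oxo-3-(prop-1-en-2-yl)spiro[4.5]dec-6-en-1-yl 2-methylpropanoate F4. Acetylation (Ac2O, DMAP, pyridine) then gives 19 directly.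

**Further compounds**

F1 | step 9 | (1R,3S,5R,10R)-6,10-dimethyl-3-(prop-1-en-2-yl)spiro[4.5]dec-6-en-1-yl acetate | C=C(C)[C@@H]1C[C@@H](OC(C)=O)[C@@]2(C1)C(C)=CCC[C@H]2C
F2 | step 11 | (1R,3S,5R,10R)-6,10-dimethyl-3-(prop-1-en-2-yl)spiro[4.5]dec-6-ene-1,8-diol, C8 configuration left open | C=C(C)[C@@H]1C[C@@H](O)[C@@]2(C1)C(C)=CC(O)C[C@H]2C
F3 | step 11 | (1R,3S,5R,10R)-1-hydroxy-6,10-dimethyl-3-(prop-1-en-2-yl)spiro[4.5]dec-6-en-8-one | C=C(C)[C@@H]1C[C@@H](O)[C@@]2(C1)C(C)=CC(=O)C[C@H]2C
F4 | step 12 | (1R,3S,5R,9R,10S)-9-hydroxy-6,10-dimethyl-8-oxo-3-(prop-1-en-2-yl)spiro[4.5]dec-6-en-1-yl 2-methylpropanoate | C=C(C)[C@@H]1C[C@@H](OC(=O)C(C)C)[C@@]2(C1)C(C)=CC(=O)[C@H](O)[C@H]2C
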